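**Retrosynthetic overview**

- The strategy rests on ring D: a benzene-1,3,5-triol (hydroxyls on C2, C4, C6) whose C1 carries the ether oxygen to ring C. Cutting its C1–C2 bond unfolds it to a methyl 3,5-dioxohexanoate (16) that already bears the ring A–B–C aryloxy group on chain C6.
- Triketide 16 comes from acylation of the methyl acetoacetate dianion at its terminal carbon by an aryloxy-N-methoxy-N-methylacetamide (13), made by O-alkylation of the ring A–B–C phenol 11.
- Rings B and C both come from one building block, 2,6-bis(benzyloxy)-4-bromophenol (4). Its hindered oxygen is arylated twice by Chan–Lam coupling; its bromine becomes the boronic acid (ring B) or the hydroxyl (ring C).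
- Rings A, B and C are bought as benzene rings and joined in the order A, B, C. Ring D is the only ring constructed, and it is formed last; six benzyl ethers are then removed.

Key step: step 9

Remark: rings are lettered A to D from the 3,5-dihydroxyphenyl end. Compound 16 is drawn as the triketone, although enol tautomers should dominate.

**Route**

Step 1
Reactants: 1 4-bromo-2,6-difluorobenzaldehyde
Product: 2 2,6-bis(benzyloxy)-4-bromobenzaldehyde
Conditions: BnOH (2.1 equiv), NaH (2.1 equiv), DMF, 0 to 50 °C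
Reagents that add atoms: benzyl alcohol, OCc1ccccc1
Why: Nucleophilic aromatic substitution (addition–elimination); both fluorines are ortho to the formyl group and fluoride is by far the better nucleofuge in this mechanism, so two benzyl oxide units should enter while the para bromine stays.

Step 2
Reactants: 2 2,6-bis(benzyloxy)-4-bromobenzaldehyde
Product: 4 2,6-bis(benzyloxy)-4-bromophenol, via aryl formate 3 (not isolated)
Conditions: mCPBA, CH2Cl2, 0 °C to rt; then K2CO3 (cat.), MeOH, rt
Reagents that add atoms: 3-chloroperoxybenzoic acid, OOC(=O)c1cccc(Cl)c1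
Why: Baeyer–Villiger oxidation of an electron-rich benzaldehyde (Dakin-type), in which the 2,6-dialkoxyaryl group migrates to oxygen to give formate 3, which mild methanolysis cleaves without touching the benzyl ethers or the bromide.

Step 3
Reactants: 4 2,6-bis(benzyloxy)-4-bromophenol; 5 3,5-bis(benzyloxy)phenylboronic acid
Product: 6 1,3-bis(benzyloxy)-2-[3,5-bis(benzyloxy)phenoxy]-5-bromobenzene (ring A–B bromide)
Conditions: 5 (2 equiv), Cu(OAc)2 (1.5 equiv), pyridine (5 equiv), 4 Å MS, CH2Cl2, dry air, rt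
Reagents that add atoms: none
Why: Chan–Lam coupling, in which the boronic acid transmetallates to divalent copper and the aryl–oxygen bond forms at room temperature; doubly ortho-substituted phenols are accepted and the aryl bromide of 4 is inert under these conditions.

Step 4
Reactants: 6 ring A–B bromide
Product: 9 {3,5-bis(benzyloxy)-4-[3,5-bis(benzyloxy)phenoxy]phenyl}boronic acid, via aryllithium 7 (not isolated), via lithium aryltriisopropoxyborate 8 (not isolated)
Conditions: n-BuLi, THF, −78 °C; B(OiPr)3, −78 °C to rt; 1 M HCl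
Reagents that add atoms: triisopropyl borate, CC(C)OB(OC(C)C)OC(C)C; water, O
Why: Bromine–lithium exchange at −78 °C is faster than any deprotonation of the benzyl ethers, and trapping of aryllithium 7 with the borate ester followed by acidic hydrolysis is the standard lithiation–borylation route to an arylboronic acid.

Step 5
Reactants: 9 ring A–B boronic acid; 4 2,6-bis(benzyloxy)-4-bromophenol
Product: 10 1,3-bis(benzyloxy)-2-{3,5-bis(benzyloxy)-4-[3,5-bis(benzyloxy)phenoxy]phenoxy}-5-bromobenzene (ring A–B–C bromide)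
Conditions: 4 (2 equiv), Cu(OAc)2 (1.5 equiv), pyridine (5 equiv), 4 Å MS, CH2Cl2, dry air, rt
Reagents that add atoms: none
Why: Second Chan–Lam coupling with the same building block, joining the unhindered C4 of ring B to the hindered oxygen of ring C while the bromine of 4 again survives as the handle for the next step.

Step 6
Reactants: 10 ring A–B–C bromide
Product: 11 3,5-bis(benzyloxy)-4-{3,5-bis(benzyloxy)-4-[3,5-bis(benzyloxy)phenoxy]phenoxy}phenol (ring A–B–C phenol)
Conditions: Pd2(dba)3 (2 mol %), tBuXPhos (8 mol %), KOH (3 equiv), 1,4-dioxane/H2O, 100 °C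
Reagents that add atoms: potassium hydroxide, [K+].[OH-]
Why: Palladium-catalysed hydroxylation of an aryl bromide with hydroxide (C–O cross-coupling with a bulky biarylphosphine), which tolerates benzyl ethers and diaryl ethers.

Step 7
Reactants: 11 ring A–B–C phenol; 12 2-chloro-N-methoxy-N-methylacetamide
Product: 13 2-(3,5-bis(benzyloxy)-4-{3,5-bis(benzyloxy)-4-[3,5-bis(benzyloxy)phenoxy]phenoxy}phenoxy)-N-methoxy-N-methylacetamide
Conditions: K2CO3, NaI (cat.), DMF, 50 °C
Reagents that add atoms: none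
Why: Williamson ether synthesis, the unhindered phenoxide of ring C displacing chloride from the α-chloroamide (SN2 with iodide catalysis).

Step 8
Reactants: 13 aryloxy N-methoxy-N-methylacetamide; 14 methyl acetoacetate
Product: 16 methyl 6-(3,5-bis(benzyloxy)-4-{3,5-bis(benzyloxy)-4-[3,5-bis(benzyloxy)phenoxy]phenoxy}phenoxy)-3,5-dioxohexanoate, via dilithium acetoacetate dianion 15 (not isolated)
Conditions: 14 (3.0 equiv), LiN(iPr)2 (5.9 equiv), THF, −78 to 0 °C; then 13, −78 to −30 °C; cold 1 M HCl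
Reagents that add atoms: none
Why: Acylation of dianion 15 at its terminal carbon by an N-methoxy-N-methylamide (Weinreb ketone synthesis); the terminal carbanion is the more nucleophilic site and the lithium-chelated adduct should not collapse before the quench, so one acyl transfer gives the 3,5-dioxo ester.

Step 9
Reactants: 16 methyl 6-aryloxy-3,5-dioxohexanoate
Product: 18 2-(3,5-bis(benzyloxy)-4-{3,5-bis(benzyloxy)-4-[3,5-bis(benzyloxy)phenoxy]phenoxy}phenoxy)benzene-1,3,5-triol (hexa-O-benzyl tetraphlorethol C, ring D unprotected), via cyclohexanetrione 17 (not isolated)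
Conditions: Mg(OMe)2 (6 equiv), MeOH–THF (degassed), 65 °C, argon; then cold 1 M HCl
Reagents that add atoms: none
Why: Magnesium methoxide converts 16 into its chelated enolate, and further deprotonation at C6, acidified by both the C5 carbonyl and the aryloxy oxygen, gives the carbon nucleophile that attacks ester carbon C1 with loss of methoxide (intramolecular Claisen condensation) to form 2-aryloxycyclohexane-1,3,5-trione 17, which should enolize at once to the phloroglucinol ring. The closest known reaction type is the Claisen cyclization of 3,5-dioxo- and 3,5,7-trioxoalkanoate esters to phloroglucinols under Mg(OMe)2 or alkali alkoxide, the laboratory counterpart of the polyketide synthase ring closure, here applied to a chain carrying an ether oxygen on C6. Ring D closes in a 6-(enolendo)-exo-trig mode, its six atoms being chain C1 to C6. No stereocenter is formed. The selectivity needed is carbon acylation from C6 over lactonization through the C5 enol oxygen: magnesium holds that oxygen in a chelate, Mg(OMe)2 in methanol should reopen any 2-pyranone to the open-chain ester, and aromatization to the phloroglucinol magnesium salt is irreversible, so the equilibrating mixture should drain to 18. Oxygen is excluded because the free phloroglucinol ring is easily oxidized in base.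

Step 10
Reactants: 18 hexa-O-benzyl tetraphlorethol C
Product: 19 tetraphlorethol C
Conditions: H2 (1 atm), 10% Pd/C, THF–MeOH, rt; filtration under argon
Reagents that add atoms: none
Why: Hydrogenolysis of six benzyl aryl ethers over palladium; the diaryl ether bonds and the phenol rings are not reduced under these conditions.

**Compound list**

1 | 4-bromo-2,6-difluorobenzaldehyde | O=Cc1c(F)cc(Br)cc1F | starting material
2 | 2,6-bis(benzyloxy)-4-bromobenzaldehyde | O=Cc1c(OCc2ccccc2)cc(Br)cc1OCc1ccccc1 | intermediate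
3 | 2,6-bis(benzyloxy)-4-bromophenyl formate | O=COc1c(OCc2ccccc2)cc(Br)cc1OCc1ccccc1 | intermediate
4 | 2,6-bis(benzyloxy)-4-bromophenol | Oc1c(OCc2ccccc2)cc(Br)cc1OCc1ccccc1 | intermediate
5 | 3,5-bis(benzyloxy)phenylboronic acid | OB(O)c1cc(OCc2ccccc2)cc(OCc2ccccc2)c1 | starting material
6 | 1,3-bis(benzyloxy)-2-[3,5-bis(benzyloxy)phenoxy]-5-bromobenzene | Brc1cc(OCc2ccccc2)c(Oc2cc(OCc3ccccc3)cc(OCc3ccccc3)c2)c(OCc2ccccc2)c1 | intermediate
7 | {3,5-bis(benzyloxy)-4-[3,5-bis(benzyloxy)phenoxy]phenyl}lithium | [Li]c1cc(OCc2ccccc2)c(Oc2cc(OCc3ccccc3)cc(OCc3ccccc3)c2)c(OCc2ccccc2)c1 | intermediate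
8 | lithium {3,5-bis(benzyloxy)-4-[3,5-bis(benzyloxy)phenoxy]phenyl}triisopropoxyborate | [Li+].CC(C)O[B-](OC(C)C)(OC(C)C)c1cc(OCc2ccccc2)c(Oc2cc(OCc3ccccc3)cc(OCc3ccccc3)c2)c(OCc2ccccc2)c1 | intermediate
9 | {3,5-bis(benzyloxy)-4-[3,5-bis(benzyloxy)phenoxy]phenyl}boronic acid | OB(O)c1cc(OCc2ccccc2)c(Oc2cc(OCc3ccccc3)cc(OCc3ccccc3)c2)c(OCc2ccccc2)c1 | intermediate
10 | 1,3-bis(benzyloxy)-2-{3,5-bis(benzyloxy)-4-[3,5-bis(benzyloxy)phenoxy]phenoxy}-5-bromobenzene | Brc1cc(OCc2ccccc2)c(Oc2cc(OCc3ccccc3)c(Oc3cc(OCc4ccccc4)cc(OCc4ccccc4)c3)c(OCc3ccccc3)c2)c(OCc2ccccc2)c1 | intermediate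
11 | 3,5-bis(benzyloxy)-4-{3,5-bis(benzyloxy)-4-[3,5-bis(benzyloxy)phenoxy]phenoxy}phenol | Oc1cc(OCc2ccccc2)c(Oc2cc(OCc3ccccc3)c(Oc3cc(OCc4ccccc4)cc(OCc4ccccc4)c3)c(OCc3ccccc3)c2)c(OCc2ccccc2)c1 | intermediate
12 | 2-chloro-N-methoxy-N-methylacetamide | CON(C)C(=O)CCl | starting material
13 | 2-(3,5-bis(benzyloxy)-4-{3,5-bis(benzyloxy)-4-[3,5-bis(benzyloxy)phenoxy]phenoxy}phenoxy)-N-methoxy-N-methylacetamide | CON(C)C(=O)COc1cc(OCc2ccccc2)c(Oc2cc(OCc3ccccc3)c(Oc3cc(OCc4ccccc4)cc(OCc4ccccc4)c3)c(OCc3ccccc3)c2)c(OCc2ccccc2)c1 | intermediate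
14 | methyl acetoacetate | COC(=O)CC(C)=O | starting material
15 | dilithium 1-methoxybuta-1,3-diene-1,3-diolate (methyl acetoacetate dianion) | [Li+].[Li+].C=C([O-])C=C([O-])OC | intermediate
16 | methyl 6-(3,5-bis(benzyloxy)-4-{3,5-bis(benzyloxy)-4-[3,5-bis(benzyloxy)phenoxy]phenoxy}phenoxy)-3,5-dioxohexanoate | COC(=O)CC(=O)CC(=O)COc1cc(OCc2ccccc2)c(Oc2cc(OCc3ccccc3)c(Oc3cc(OCc4ccccc4)cc(OCc4ccccc4)c3)c(OCc3ccccc3)c2)c(OCc2ccccc2)c1 | intermediate
17 | 2-(3,5-bis(benzyloxy)-4-{3,5-bis(benzyloxy)-4-[3,5-bis(benzyloxy)phenoxy]phenoxy}phenoxy)cyclohexane-1,3,5-trione | O=C1CC(=O)C(Oc2cc(OCc3ccccc3)c(Oc3cc(OCc4ccccc4)c(Oc4cc(OCc5ccccc5)cc(OCc5ccccc5)c4)c(OCc4ccccc4)c3)c(OCc3ccccc3)c2)C(=O)C1 | intermediate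
18 | 2-(3,5-bis(benzyloxy)-4-{3,5-bis(benzyloxy)-4-[3,5-bis(benzyloxy)phenoxy]phenoxy}phenoxy)benzene-1,3,5-triol | Oc1cc(O)c(Oc2cc(OCc3ccccc3)c(Oc3cc(OCc4ccccc4)c(Oc4cc(OCc5ccccc5)cc(OCc5ccccc5)c4)c(OCc4ccccc4)c3)c(OCc3ccccc3)c2)c(O)c1 | intermediate
19 | tetraphlorethol C | Oc1cc(O)cc(Oc2c(O)cc(Oc3c(O)cc(Oc4c(O)cc(O)cc4O)cc3O)cc2O)c1 | target

**Step count**

Total steps: 10. Longest linear sequence: 10 steps (1 to 19).

**Steps most likely to fail**

Step 9 (key step). O-Acylation through the C5 enol oxygen may outrun carbon acylation and the lactone may not reopen. Methoxide may also cut the 1,3-diketone at the activated C5 carbonyl (retro-Claisen), or the magnesium chelate may never reach the C6 enolate. The fallback brings ring D in as an aromatic ring instead of building it. It sets out from bromide 10, which is taken through the lithiation–borylation of step 4, by way of the ring A–B–C aryllithium F1 and the lithium aryltriisopropoxyborate F2 (neither isolated), to the ring A–B–C boronic acid F3. Chan–Lam coupling of F3 with a further portion of bromophenol 4 (conditions of step 5) should give the ring A–B–C–D bromide F4. Palladium-catalysed hydroxylation as in step 6 then gives octa-O-benzyl tetraphlorethol C with a free ring D 4-hydroxyl F5. Hydrogenolysis of its eight benzyl ethers (conditions of step 10) comes back to the route at 19.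

Step 5 (step 3 runs the same risk on cheaper material, where excess boronic acid 5 can be spent). Oxidation of the electron-rich, doubly ortho-substituted phenol by divalent copper and air, and protodeboronation or hydroxylation of the boronic acid, may compete with slow C–O bond formation at the hindered oxygen. The fallback replaces the oxidative boron-to-oxygen coupling by a copper-catalysed Ullmann etherification with a halogen-free ring C phenol that already carries the side chain. It sets out from 4 and 6. Bromophenol 4 is hydroxylated under the conditions of step 6 to 2,6-bis(benzyloxy)benzene-1,4-diol F6 (kept under argon). Its unhindered, more acidic 4-hydroxyl is alkylated with one equivalent of 12 (K2CO3, acetone, rt) to 2-[3,5-bis(benzyloxy)-4-hydroxyphenoxy]-N-methoxy-N-methylacetamide F7. Ullmann coupling of F7 with bromide 6 (CuI, picolinic acid, K3PO4, DMSO, 90 °C) comes back to the route at 13, making steps 4 to 7 unnecessary.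

Step 8. Proton transfer from the α-aryloxy amide to the strongly basic dianion may return starting material, and the 3,5-dioxo ester may lactonize or be cleaved during acidic work-up and on silica. The fallback uses carbonyl addition and oxidation in place of acyl substitution. It sets out from 13, which is reduced with iBu2AlH (THF, −78 °C) to the aryloxyacetaldehyde F8. Addition of dianion 15 at −78 °C should give racemic methyl 6-aryloxy-5-hydroxy-3-oxohexanoate F9. Oxidation of the carbinol with Dess–Martin periodinane (NaHCO3, CH2Cl2, rt) comes back to the route at 16.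

**Further compounds**

F1 | step 9 | (3,5-bis(benzyloxy)-4-{3,5-bis(benzyloxy)-4-[3,5-bis(benzyloxy)phenoxy]phenoxy}phenyl)lithium | [Li]c1cc(OCc2ccccc2)c(Oc2cc(OCc3ccccc3)c(Oc3cc(OCc4ccccc4)cc(OCc4ccccc4)c3)c(OCc3ccccc3)c2)c(OCc2ccccc2)c1
F2 | step 9 | lithium (3,5-bis(benzyloxy)-4-{3,5-bis(benzyloxy)-4-[3,5-bis(benzyloxy)phenoxy]phenoxy}phenyl)triisopropoxyborate | [Li+].CC(C)O[B-](OC(C)C)(OC(C)C)c1cc(OCc2ccccc2)c(Oc2cc(OCc3ccccc3)c(Oc3cc(OCc4ccccc4)cc(OCc4ccccc4)c3)c(OCc3ccccc3)c2)c(OCc2ccccc2)c1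
F3 | step 9 | (3,5-bis(benzyloxy)-4-{3,5-bis(benzyloxy)-4-[3,5-bis(benzyloxy)phenoxy]phenoxy}phenyl)boronic acid | OB(O)c1cc(OCc2ccccc2)c(Oc2cc(OCc3ccccc3)c(Oc3cc(OCc4ccccc4)cc(OCc4ccccc4)c3)c(OCc3ccccc3)c2)c(OCc2ccccc2)c1
F4 | step 9 | 1,3-bis(benzyloxy)-2-(3,5-bis(benzyloxy)-4-{3,5-bis(benzyloxy)-4-[3,5-bis(benzyloxy)phenoxy]phenoxy}phenoxy)-5-bromobenzene | Brc1cc(OCc2ccccc2)c(Oc2cc(OCc3ccccc3)c(Oc3cc(OCc4ccccc4)c(Oc4cc(OCc5ccccc5)cc(OCc5ccccc5)c4)c(OCc4ccccc4)c3)c(OCc3ccccc3)c2)c(OCc2ccccc2)c1
F5 | step 9 | 3,5-bis(benzyloxy)-4-(3,5-bis(benzyloxy)-4-{3,5-bis(benzyloxy)-4-[3,5-bis(benzyloxy)phenoxy]phenoxy}phenoxy)phenol | Oc1cc(OCc2ccccc2)c(Oc2cc(OCc3ccccc3)c(Oc3cc(OCc4ccccc4)c(Oc4cc(OCc5ccccc5)cc(OCc5ccccc5)c4)c(OCc4ccccc4)c3)c(OCc3ccccc3)c2)c(OCc2ccccc2)c1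
F6 | step 5 | 2,6-bis(benzyloxy)benzene-1,4-diol | Oc1cc(OCc2ccccc2)c(O)c(OCc2ccccc2)c1
F7 | step 5 | 2-[3,5-bis(benzyloxy)-4-hydroxyphenoxy]-N-methoxy-N-methylacetamide | CON(C)C(=O)COc1cc(OCc2ccccc2)c(O)c(OCc2ccccc2)c1
F8 | step 8 | 2-(3,5-bis(benzyloxy)-4-{3,5-bis(benzyloxy)-4-[3,5-bis(benzyloxy)phenoxy]phenoxy}phenoxy)acetaldehyde | O=CCOc1cc(OCc2ccccc2)c(Oc2cc(OCc3ccccc3)c(Oc3cc(OCc4ccccc4)cc(OCc4ccccc4)c3)c(OCc3ccccc3)c2)c(OCc2ccccc2)c1
F9 | step 8 | methyl 6-(3,5-bis(benzyloxy)-4-{3,5-bis(benzyloxy)-4-[3,5-bis(benzyloxy)phenoxy]phenoxy}phenoxy)-5-hydroxy-3-oxohexanoate (racemic) | COC(=O)CC(=O)CC(O)COc1cc(OCc2ccccc2)c(Oc2cc(OCc3ccccc3)c(Oc3cc(OCc4ccccc4)cc(OCc4ccccc4)c3)c(OCc3ccccc3)c2)c(OCc2ccccc2)c1
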